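## The problem

Compound 24 (C33H42O5) joins two halves through one C–C bond: C1 of a trans-fused eudesmane (rings A and B) carries C4′ of a 5′,7′,8′-trimethoxy-2′-phenyl-4′H-chromene (pyran ring C, benzo ring D). The decalin holds five stereocentres: the quaternary C10, the ring-fusion carbon C5, C1, C7, and the tertiary carbinol C4, whose methyl group is axial and 1,3-diaxial to the C10 methyl. A sixth stereocentre, C4′, lies outside the bicycle on the linking bond. Only C7 with its isopropenyl group corresponds to a cheap chiral building block. Through the conformation of a ring it can govern C1, C4, C5 and C10, but it is too remote to bias C4′. The tertiary alcohol (dehydration), the cyclic enol ether of the 4H-chromene (acid hydrolysis, re-oxidation to the pyrylium ion) and the isopropenyl group (acid, hydrogenation) forbid strong acid, hydrogenation and long protecting-group sequences late in the route. Rings A and B are the transannularly folded form of a cyclodeca-1(10),4-diene: removing the C5–C10 bond, the C4 hydroxyl and the C1 substituent leaves germacrene A (15), whose only stereocentre is C7. In that ten-membered ring, C2–C3 is the one bond between two allylic methylene carbons, so an allylic carbanion and an allylic halide can close it. The flavene is the reduced form of a flavylium cation (22) that is electrophilic at C4′, the kind of electrophile that could trigger the refolding at C1.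

## Retrosynthesis

Terpene carbons carry germacrane/eudesmane numbers; flavene atoms carry primed numbers.

**24 ⇒ 15 + 22 + water.** Three bonds are cut together: C1–C4′, C5–C10 and C4–O. Read forward, C1 of germacrene A (15) attacks C4′ of the flavylium salt 22, C5 closes onto C10 across the ring, and water caps C4. The neighbouring cuts build the decalin first and then append or construct the heterocycle on a hindered C1 next to a quaternary carbon; they need many more steps and set the C4 carbinol separately. This cut reduces a six-stereocentre target to a one-stereocentre hydrocarbon and a flat cation. It asks that a stabilised flavylium ion be electrophilic enough for an unactivated trisubstituted alkene, that proton-induced cyclisation of 15 be suppressed, and it offers no control of C4′, so the 4′-epimer must be separated.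

**22 ⇒ 19 + 20.** The pyrylium ring is opened at O1′–C2′ and C3′–C4′ into 2-hydroxy-3,4,6-trimethoxybenzaldehyde (19) and acetophenone (20), the classical acid condensation. Aldehyde 19 is traced through 2,3,4,6-tetramethoxybenzaldehyde (18) and 1,2,3,5-tetramethoxybenzene (17) to 3,4,5-trimethoxyphenol (16). Simpler salicylaldehydes such as o-vanillin are not suitable, because the two methoxy groups meta to the phenol cannot be added by electrophilic substitution. Arene 17 has only one kind of free position, and the forward route needs only a selective demethylation next to the formyl group.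

**15 ⇒ 14.** The C2–H bond is exchanged for a C2–SO2Ph bond. The sulfone acidifies C2 for ring closure and is removed by hydride substitution under palladium catalysis, which must leave the C1=C10 alkene in place and E.

**14 ⇒ 12 (key disconnection, C2–C3).** Other ring bonds are worse choices. Cutting C6–C7 or C7–C8 would put the only stereocentre into the ring-closing step. Forming C1=C10 or C4=C5 by olefination or metathesis would leave the E geometry of a trisubstituted alkene in a strained ring to chance. C2–C3 is remote from C7, lies between two alkenes whose geometry can be fixed in an open chain, and pairs a sulfonyl-stabilised allylic carbanion (C2) with a primary allylic bromide (C3). The precursor 12 is an acyclic triene with one stereocentre. The forward step must favour cyclisation over oligomerisation and α- over γ-alkylation.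

**12 ⇒ 10 ⇒ 9 ⇒ 8.** The C3 arm is cut at C4=C5: a stabilised α-methyl ylide on aldehyde 8 gives the E enoate 9, reduction gives alcohol 10, and bromination gives 12. The bromide is made last because it would not survive sulfinate, hydride or ylide chemistry.

**8 ⇒ 7 ⇒ 4 ⇒ 3 ⇒ 2.** The C2 arm is cut at C1=C10 by Horner–Wadsworth–Emmons olefination of the methyl ketone 2, followed by reduction to alcohol 4, conversion to sulfone 7 and unmasking of aldehyde 8. Adding a vinyl metal to the ketone and transposing the tertiary allylic alcohol with sulfinate would be shorter. It was rejected because it distinguishes methyl from methylene only weakly in an equilibrating allyl intermediate, so a large share of Z isomer would enter the ring. The olefination has a kinetic E bias, and alcohol 4 is a point where the minor isomer can be removed. The price is that the two carbonyl groups must be differentiated, which the keto acetal 2 does.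

**2 ⇒ 1.** Reconnecting the ketone and the masked aldehyde gives the ring alkene of (R)-limonene (1). Its C4 becomes C7 with the correct configuration, and the isopropenyl group is already present. The forward step needs ozone to select the trisubstituted over the 1,1-disubstituted alkene.

## Roads not taken

**Alternative 1:** Ring B is cut at C6–C7. In the forward step TiCl4 activates the C4 ketone of the ring-A α-methylene ketone A1, and C7 of its allylsilane chain adds to C6 (intramolecular Hosomi–Sakurai reaction). This closes ring B, releases the isopropenyl group and gives the nor-ketone A2 after protonation at C5. The merits are a reliable, well-known annulation and a thermodynamically correctable trans ring fusion; no labile ten-membered diene is handled. The weak points are these. C10 and C1 must be set enantioselectively beforehand, and C7 is formed in the cyclisation with its isopropenyl orientation still to be proven. Methyl addition to the C4 ketone is expected to come from the face away from the axial C10 methyl and so to give the C4 epimer of the required carbinol, which forces a methylenation, epoxidation and reduction detour. The whole flavene must still be built on the C1 side chain, again without control of C4′. This road is safer step by step and would probably be preferred if certainty mattered most. The chosen plan offers about half the length and sets C1, C4, C5 and C10 in one operation from C7, but depends on an untested coupling.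

**Alternative 2:** The pyran ring is cut at C2′=C3′. In the forward step the titanium ethylidene made from TiCl4, Zn, PbCl2, TMEDA and CH3CHBr2 exchanges with the C4′ vinyl group of benzoate A3, and the new alkylidene olefinates the ester carbonyl to give the silyl-protected target A4. The merit is real: the acid-sensitive enol ether is formed last under non-acidic conditions, and C4′ is a stereocentre of an isolable precursor, so it can be set or separated before the end. In this respect the road is better than the chosen one, which cannot control C4′. Its weak points are a hindered aryl benzoate flanked by a methoxy group, a large excess of low-valent titanium in the presence of the isopropenyl group, and above all the long conventional synthesis of A3 with all six stereocentres. The chosen plan answers with brevity and convergence, and accepts a separation of C4′ epimers.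

**Alternative 3:** Ring A is cut at C3=C4. In the forward step the second-generation Grubbs catalyst joins the allyl group on C1 to the isopropenyl group on C5 of diene acetal A5, with loss of ethylene, to give A6. Ring-closing metathesis to a cyclohexene is dependable, and ring B with C7 could come from the chiral pool, so the carbocycle would be secured early. The weak points are these. A5 carries a second isopropenyl group on C7 that competes for the catalyst. The trisubstituted alkene forms slowly. The C3=C4 alkene must then be hydrated to the equatorial C4 alcohol in the presence of the C7 isopropenyl group, where hydrogen-atom-transfer hydration would attack the wrong alkene and opening of the α-epoxide meets opposing regiochemical and stereoelectronic demands. The flavene again has to be assembled stepwise from the C1 acetal. This road gives better control of each ring-forming event, whereas the chosen plan installs the C4 carbinol with the correct configuration automatically and in far fewer steps.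

Key step: step 9

Remark on the chemistry: the coupling in step 15 is assumed to give both C4′ epimers, from which 24 (4′S) is separated; the minor 2Z isomer formed in step 2 is removed at alcohol 4.

## Route

Step 1
Reactants: 1 (R)-(+)-limonene
Product: 2 (5R)-7,7-dimethoxy-5-(prop-1-en-2-yl)heptan-2-one
Conditions: O3 (1 equiv), CH2Cl2/MeOH, −78 °C; Me2S, −78 °C → rt; TsOH·H2O (cat.), rt; NaHCO3
Reagents that add atoms: ozone, [O-][O+]=O; methanol, CO
Why: Ozonolysis (Criegee cleavage) takes the more electron-rich trisubstituted ring alkene before the 1,1-disubstituted one; after reduction of the peroxides, acid in methanol acetalises only the aldehyde because a methyl ketone forms its dimethyl ketal far less readily, and the stereocentre is not touched.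

Step 2
Reactants: 2 (5R)-7,7-dimethoxy-5-(prop-1-en-2-yl)heptan-2-one
Product: 3 ethyl (2E,6R)-8,8-dimethoxy-3-methyl-6-(prop-1-en-2-yl)oct-2-enoate
Conditions: (EtO)2P(O)CH2CO2Et, NaH, THF, 0 °C → rt
Reagents that add atoms: triethyl phosphonoacetate, CCOC(=O)CP(=O)(OCC)OCC
Why: Horner–Wadsworth–Emmons olefination of a methyl alkyl ketone places the ester trans to the longer chain preferentially, so the E isomer should predominate; the minor Z isomer is carried to step 3 and removed there.

Step 3
Reactants: 3 ethyl (2E,6R)-8,8-dimethoxy-3-methyl-6-(prop-1-en-2-yl)oct-2-enoate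
Product: 4 (2E,6R)-8,8-dimethoxy-3-methyl-6-(prop-1-en-2-yl)oct-2-en-1-ol
Conditions: i-Bu2AlH (2.2 equiv), CH2Cl2, −78 °C; aq. potassium sodium tartrate; chromatography on silica gel (AgNO3-doped if needed) to remove the 2Z isomer
Reagents that add atoms: none
Why: 1,2-Reduction of the enoate by the aluminium hydride leaves acetal and alkenes untouched, and E and Z allylic alcohols of this type are separable on silica gel, so the C1=C10 geometry is secured here.

Step 4
Reactants: 4 (2E,6R)-8,8-dimethoxy-3-methyl-6-(prop-1-en-2-yl)oct-2-en-1-ol
Product: 7 {[(2E,6R)-8,8-dimethoxy-3-methyl-6-(prop-1-en-2-yl)oct-2-en-1-yl]sulfonyl}benzene, via allylic mesylate 5 (not isolated), via allylic bromide 6 (not isolated)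
Conditions: MsCl, Et3N, THF, −40 °C; LiBr, 0 °C; then PhSO2Na, DMF, rt
Reagents that add atoms: sodium benzenesulfinate, [Na+].[O-]S(=O)c1ccccc1
Why: Mesylation and bromide exchange convert the primary allylic alcohol without transposition, and S-alkylation of the sulfinate (SN2) gives the sulfone with the E alkene intact; the medium is never acidic, so the acetal survives.

Step 5
Reactants: 7 {[(2E,6R)-8,8-dimethoxy-3-methyl-6-(prop-1-en-2-yl)oct-2-en-1-yl]sulfonyl}benzene
Product: 8 (3R,6E)-6-methyl-8-(phenylsulfonyl)-3-(prop-1-en-2-yl)oct-6-enal
Conditions: TsOH·H2O (cat.), acetone/H2O, rt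
Reagents that add atoms: water, O
Why: Acid-catalysed acetal hydrolysis under mild conditions spares the alkenes and the sulfone; the stereocentre is β to the aldehyde and cannot epimerise.

Step 6
Reactants: 8 (3R,6E)-6-methyl-8-(phenylsulfonyl)-3-(prop-1-en-2-yl)oct-6-enal
Product: 9 ethyl (2E,5R,8E)-2,8-dimethyl-10-(phenylsulfonyl)-5-(prop-1-en-2-yl)deca-2,8-dienoate
Conditions: Ph3P=C(CH3)CO2Et, CH2Cl2, rt
Reagents that add atoms: ethyl 2-(triphenylphosphoranylidene)propanoate, CCOC(=O)C(C)=P(c1ccccc1)(c1ccccc1)c1ccccc1
Why: The Wittig reaction of an aldehyde with this stabilised α-methyl ylide gives the E trisubstituted enoate with high selectivity, which sets the C4=C5 geometry; the ylide is too weak a base to deprotonate the sulfone.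

Step 7
Reactants: 9 ethyl (2E,5R,8E)-2,8-dimethyl-10-(phenylsulfonyl)-5-(prop-1-en-2-yl)deca-2,8-dienoate
Product: 10 (2E,5R,8E)-2,8-dimethyl-10-(phenylsulfonyl)-5-(prop-1-en-2-yl)deca-2,8-dien-1-ol
Conditions: i-Bu2AlH (2.2 equiv), CH2Cl2, −78 °C; aq. potassium sodium tartrate
Reagents that add atoms: none
Why: 1,2-Reduction of the enoate to the allylic alcohol; sulfones are inert to the aluminium hydride at this temperature.

Step 8
Reactants: 10 (2E,5R,8E)-2,8-dimethyl-10-(phenylsulfonyl)-5-(prop-1-en-2-yl)deca-2,8-dien-1-ol
Product: 12 {[(2E,6R,8E)-10-bromo-3,9-dimethyl-6-(prop-1-en-2-yl)deca-2,8-dien-1-yl]sulfonyl}benzene, via allylic mesylate 11 (not isolated)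
Conditions: MsCl, Et3N, THF, −40 °C; LiBr, 0 °C; used at once
Reagents that add atoms: lithium bromide, [Li+].[Br-]
Why: Mesylate-to-bromide exchange (SN2) on a primary allylic alcohol gives the bromide without loss of alkene geometry under non-acidic conditions that spare the isopropenyl group.

Step 9
Reactants: 12 {[(2E,6R,8E)-10-bromo-3,9-dimethyl-6-(prop-1-en-2-yl)deca-2,8-dien-1-yl]sulfonyl}benzene
Product: 14 {[(2E,6R,8E)-3,9-dimethyl-6-(prop-1-en-2-yl)cyclodeca-2,8-dien-1-yl]sulfonyl}benzene, that is (1(10)E,4E,7R)-2-(phenylsulfonyl)germacra-1(10),4,11-triene as both C2 epimers, via potassium sulfonyl carbanion 13 (not isolated)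
Conditions: KN(SiMe3)2 (1.3 equiv), THF, −20 °C, slow addition of 12 by syringe pump to a final 0.003 M; then 0 °C; aq. NH4Cl
Reagents that add atoms: none
Why: The amide base removes a C2 proton, which is both allylic and α to the sulfone, and the α-carbon of carbanion 13 displaces bromide from the primary allylic C3 in an intramolecular SN2 reaction that forms C2–C3. The closest known reaction type is the intramolecular alkylation of sulfur-stabilised allylic carbanions by allylic halides, which has been used to close (E,E)-cyclodeca-1,5-dienes and larger terpenoid rings. The ten-membered ring closes in the 10-exo-tet mode. The one new stereocentre, C2, needs no control because both epimers converge in step 10; C7 is untouched, so the ring is a single enantiomer. Cyclisation must beat oligomerisation, which slow addition into base at high dilution provides. Alkylation must occur at the α- and not the γ-carbon, which the sulfonyl group secures by localising the charge on C2. Direct displacement rather than SN2′ attack at C5 is favoured by the unhindered primary bromide and by the smaller, more strained ring the alternative would form. Both alkenes enter as E and are configurationally stable under these conditions, and the temperature is kept low because the product is a 1,5-diene prone to Cope rearrangement.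

Step 10
Reactants: 14 (1(10)E,4E,7R)-2-(phenylsulfonyl)germacra-1(10),4,11-triene
Product: 15 (1E,5E,8R)-1,5-dimethyl-8-(prop-1-en-2-yl)cyclodeca-1,5-diene, that is (7R)-germacrene A
Conditions: PdCl2(dppp) (5 mol %), LiBHEt3 (2.5 equiv), THF, 0 °C; cold aqueous work-up; rapid chromatography on Et3N-deactivated silica gel; stored cold in pentane
Reagents that add atoms: none
Why: Palladium-catalysed reductive desulfonylation of an allylic sulfone: zerovalent palladium, formed from the divalent precatalyst by the hydride, ionises the allylic C–S bond and hydride is delivered to the less substituted allyl terminus C2, so the C1=C10 alkene should stay in place and E; cold, non-acidic handling avoids Cope rearrangement and proton-induced cyclisation of the product.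

Step 11
Reactants: 16 3,4,5-trimethoxyphenol
Product: 17 1,2,3,5-tetramethoxybenzene
Conditions: MeI, K2CO3, acetone, reflux
Reagents that add atoms: iodomethane, CI
Why: Williamson O-methylation of the phenoxide.

Step 12
Reactants: 17 1,2,3,5-tetramethoxybenzene
Product: 18 2,3,4,6-tetramethoxybenzaldehyde
Conditions: POCl3, DMF, 0 → 60 °C; then H2O
Reagents that add atoms: N,N-dimethylformamide, CN(C)C=O; water, O
Why: Vilsmeier–Haack formylation of a strongly activated arene whose two free positions are equivalent by symmetry, so only one aldehyde can form.

Step 13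
Reactants: 18 2,3,4,6-tetramethoxybenzaldehyde
Product: 19 2-hydroxy-3,4,6-trimethoxybenzaldehyde
Conditions: BCl3 (1.1 equiv), CH2Cl2, −78 → 0 °C; then H2O
Reagents that add atoms: none
Why: Boron chelation between the formyl oxygen and an ortho methoxy group followed by chloride attack on its methyl group cleaves only an ortho ether; of the two, the C2 methoxy group, buttressed by the C3 methoxy group and twisted out of the ring plane, is expected to go first, and the regiochemistry is to be confirmed by NOE before use.

Step 14
Reactants: 19 2-hydroxy-3,4,6-trimethoxybenzaldehyde; 20 acetophenone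
Product: 22 5,7,8-trimethoxy-2-phenylchromenylium (5,7,8-trimethoxyflavylium) tetrafluoroborate, via 2-hydroxychalcone 21 (not isolated)
Conditions: HBF4·OEt2, AcOH, rt; precipitation with Et2O; recrystallised and dried free of acid
Reagents that add atoms: tetrafluoroboric acid, [H+].F[B-](F)(F)F
Why: Acid-mediated aldol condensation gives the 2-hydroxychalcone, whose phenol adds to the protonated ketone and loses water to give the aromatic benzopyrylium ion (classical flavylium synthesis); the salt precipitates and can be freed from excess acid.

Step 15
Reactants: 15 (7R)-germacrene A; 22 5,7,8-trimethoxyflavylium tetrafluoroborate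
Product: 24 (1S,4R,5R,7R,10S)-1-[(4S)-5,7,8-trimethoxy-2-phenyl-4H-chromen-4-yl]eudesm-11-en-4-ol, via eudesm-4-yl cation 23 (not isolated)
Conditions: 22 (1.2 equiv), 2,6-di-tert-butyl-4-methylpyridine (1.5 equiv), H2O (10 equiv), CH2Cl2/(CF3)2CHOH (4:1), −20 → 0 °C, dark; aq. NaHCO3; chromatographic separation of the C4′ epimer
Reagents that add atoms: water, O
Why: Proposed new method: the 4-unsubstituted flavylium ion is a stabilised carbenium ion that accepts π-nucleophiles at C4′, and in the crossed conformer of 15 the C1=C10 and C4=C5 bonds lie face to face, so attack of C1 on C4′ should be assisted by C5–C10 bond formation and end in the tertiary C4 cation 23, which water captures; the closest known reaction types are the transannular cyclisation of (E,E)-germacra-1(10),4-dienes to 4-hydroxyeudesmanes started by protons, bromonium or selenium electrophiles, and the addition of silyl enol ethers, allylsilanes or vinylphenols to C4 of flavylium salts; anti addition across both E alkenes in the conformer with a pseudo-equatorial isopropenyl group sets the 1β substituent, the 10β methyl, the 5α hydrogen and the 4α hydroxyl from C7, whereas the face of the flavylium ion, and hence C4′, is not expected to be controlled; the hindered pyridine takes up the proton released so that acid cannot cyclise unreacted 15.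

## Compound list

1 | (R)-(+)-limonene, (4R)-1-methyl-4-(prop-1-en-2-yl)cyclohex-1-ene | CC1=CC[C@@H](CC1)C(C)=C | starting material
2 | (5R)-7,7-dimethoxy-5-(prop-1-en-2-yl)heptan-2-one | C=C(C)[C@H](CCC(C)=O)CC(OC)OC | intermediate
3 | ethyl (2E,6R)-8,8-dimethoxy-3-methyl-6-(prop-1-en-2-yl)oct-2-enoate | C=C(C)[C@H](CC/C(C)=C/C(=O)OCC)CC(OC)OC | intermediate
4 | (2E,6R)-8,8-dimethoxy-3-methyl-6-(prop-1-en-2-yl)oct-2-en-1-ol | C=C(C)[C@H](CC/C(C)=C/CO)CC(OC)OC | intermediate
5 | (2E,6R)-8,8-dimethoxy-3-methyl-6-(prop-1-en-2-yl)oct-2-en-1-yl methanesulfonate | C=C(C)[C@H](CC/C(C)=C/COS(C)(=O)=O)CC(OC)OC | intermediate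
6 | (2E,6R)-1-bromo-8,8-dimethoxy-3-methyl-6-(prop-1-en-2-yl)oct-2-ene | C=C(C)[C@H](CC/C(C)=C/CBr)CC(OC)OC | intermediate
7 | {[(2E,6R)-8,8-dimethoxy-3-methyl-6-(prop-1-en-2-yl)oct-2-en-1-yl]sulfonyl}benzene | C=C(C)[C@H](CC/C(C)=C/CS(=O)(=O)c1ccccc1)CC(OC)OC | intermediate
8 | (3R,6E)-6-methyl-8-(phenylsulfonyl)-3-(prop-1-en-2-yl)oct-6-enal | C=C(C)[C@H](CC/C(C)=C/CS(=O)(=O)c1ccccc1)CC=O | intermediate
9 | ethyl (2E,5R,8E)-2,8-dimethyl-10-(phenylsulfonyl)-5-(prop-1-en-2-yl)deca-2,8-dienoate | C=C(C)[C@H](CC/C(C)=C/CS(=O)(=O)c1ccccc1)C/C=C(\C)C(=O)OCC | intermediate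
10 | (2E,5R,8E)-2,8-dimethyl-10-(phenylsulfonyl)-5-(prop-1-en-2-yl)deca-2,8-dien-1-ol | C=C(C)[C@H](CC/C(C)=C/CS(=O)(=O)c1ccccc1)C/C=C(\C)CO | intermediate
11 | (2E,5R,8E)-2,8-dimethyl-10-(phenylsulfonyl)-5-(prop-1-en-2-yl)deca-2,8-dien-1-yl methanesulfonate | C=C(C)[C@H](CC/C(C)=C/CS(=O)(=O)c1ccccc1)C/C=C(\C)COS(C)(=O)=O | intermediate
12 | {[(2E,6R,8E)-10-bromo-3,9-dimethyl-6-(prop-1-en-2-yl)deca-2,8-dien-1-yl]sulfonyl}benzene | C=C(C)[C@H](CC/C(C)=C/CS(=O)(=O)c1ccccc1)C/C=C(\C)CBr | intermediate
13 | potassium salt of the C2 (α-sulfonyl, allylic) carbanion of 12 | C=C(C)[C@H](CC/C(C)=C/[CH-]S(=O)(=O)c1ccccc1)C/C=C(\C)CBr.[K+] | intermediate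
14 | {[(2E,6R,8E)-3,9-dimethyl-6-(prop-1-en-2-yl)cyclodeca-2,8-dien-1-yl]sulfonyl}benzene, (1(10)E,4E,7R)-2-(phenylsulfonyl)germacra-1(10),4,11-triene, both C2 epimers | C=C(C)[C@@H]1CC/C(C)=C/C(S(=O)(=O)c2ccccc2)C/C(C)=C/C1 | intermediate
15 | (1E,5E,8R)-1,5-dimethyl-8-(prop-1-en-2-yl)cyclodeca-1,5-diene, (7R)-germacrene A | C=C(C)[C@@H]1CC/C(C)=C/CC/C(C)=C/C1 | intermediate
16 | 3,4,5-trimethoxyphenol | COc1cc(O)cc(OC)c1OC | starting material
17 | 1,2,3,5-tetramethoxybenzene | COc1cc(OC)c(OC)c(OC)c1 | intermediate
18 | 2,3,4,6-tetramethoxybenzaldehyde | COc1cc(OC)c(C=O)c(OC)c1OC | intermediate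
19 | 2-hydroxy-3,4,6-trimethoxybenzaldehyde | COc1cc(OC)c(C=O)c(O)c1OC | intermediate
20 | acetophenone | CC(=O)c1ccccc1 | starting material
21 | (E)-3-(2-hydroxy-3,4,6-trimethoxyphenyl)-1-phenylprop-2-en-1-one | COc1cc(OC)c(/C=C/C(=O)c2ccccc2)c(O)c1OC | intermediate
22 | 5,7,8-trimethoxy-2-phenylchromenylium tetrafluoroborate | COc1cc(OC)c(OC)c2[o+]c(-c3ccccc3)ccc12.F[B-](F)(F)F | intermediate
23 | (1S,5S,7R,10R)-1-[(4S)-5,7,8-trimethoxy-2-phenyl-4H-chromen-4-yl]eudesm-11-en-4-ylium tetrafluoroborate (C4 cation) | C=C(C)[C@@H]1CC[C@]2(C)[C@@H](C1)[C+](C)CC[C@H]2[C@H]1C=C(c2ccccc2)Oc2c(OC)c(OC)cc(OC)c21.F[B-](F)(F)F | intermediate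
24 | (1S,4R,5R,7R,10S)-1-[(4S)-5,7,8-trimethoxy-2-phenyl-4H-chromen-4-yl]eudesm-11-en-4-ol (1β-flavenyl, 4α-OH, 5α-H, 7β-isopropenyl, 10β-methyl) | C=C(C)[C@@H]1CC[C@]2(C)[C@@H](C1)[C@](C)(O)CC[C@H]2[C@H]1C=C(c2ccccc2)Oc2c(OC)c(OC)cc(OC)c21 | target

## Step count and least certain steps

Total: 15 steps. Longest linear sequence: 11 steps (steps 1–10 and 15, from 1 to 24); the flavylium branch is 4 steps (11–14).

**Step 15 (proposed new method).** The polymethoxylated flavylium ion may be too weak an electrophile for an unactivated trisubstituted alkene. Hydration of the flavylium ion to its hemiketal and chalcone, and proton-induced cyclisation of 15 to selinene-type products, could then outrun C–C bond formation. The C4 cation may also lose a proton instead of capturing water, and facial selectivity at C4′ is likely to be poor. The fallback uses known reactions only, sets out from 15 and returns at 24. N-Bromosuccinimide in aqueous acetone at 0 °C (bromonium-initiated transannular cyclisation with capture by water, a known reaction of (E,E)-germacra-1(10),4-dienes) should give 1β-bromoeudesm-11-en-4α-ol F1. Its C1 radical (Bu3SnH, AIBN, benzene, 80 °C, slow addition) is added in a Giese reaction to the β-carbon of chalcone 21, which is prepared separately from 19 and 20 with KOH in ethanol. This gives the keto phenol 3-(2-hydroxy-3,4,6-trimethoxyphenyl)-3-(4α-hydroxyeudesm-11-en-1β-yl)-1-phenylpropan-1-one F2. Cyclodehydration with pyridinium p-toluenesulfonate in toluene over 4 Å molecular sieves closes the 4H-chromene to 24 and its C4′ epimer. This path is longer and is expected to be slow at the hindered radical addition, but each reaction type is established.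

**Step 9 (key step).** Intermolecular alkylation (oligomerisation) may compete with the strained ten-membered closure, and the base may cause elimination or proton shuffling of the allylic bromide. The fallback replaces the carbanion closure by a reductive allyl–allyl coupling; it sets out from 4 and returns at 15.
- Acetal hydrolysis (TsOH·H2O, acetone/H2O) gives (3R,6E)-8-hydroxy-6-methyl-3-(prop-1-en-2-yl)oct-6-enal F3.
- Wittig reaction with Ph3P=C(CH3)CO2Et gives ethyl (2E,5R,8E)-10-hydroxy-2,8-dimethyl-5-(prop-1-en-2-yl)deca-2,8-dienoate F4.
- Reduction with i-Bu2AlH gives (2E,5R,8E)-2,8-dimethyl-5-(prop-1-en-2-yl)deca-2,8-diene-1,10-diol F5.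
- PBr3 in Et2O at −10 °C gives (2E,5R,8E)-1,10-dibromo-2,8-dimethyl-5-(prop-1-en-2-yl)deca-2,8-diene F6.
- Zerovalent nickel (Ni(CO)4, N-methylpyrrolidone, 50 °C, slow addition), a known way to close bis(allylic bromides) to 1,5-cycloalkadienes, couples C2 with C3 and gives 15 directly.

The allylnickel intermediates can scramble alkene geometry, so isomers would have to be separated. In return no sulfur auxiliary is needed, which also removes step 10, the allylic C–S hydrogenolysis on a Cope-prone diene and the other delicate operation of the main line.

**Step 2.** The E/Z selectivity of the olefination of a methyl alkyl ketone is incomplete, which costs material and relies on the separation at 4. The fallback builds the alkene by syn carbometalation; it sets out from 2 and returns at 4. Enol phosphate formation and elimination (LiN(i-Pr)2, THF, −78 °C; ClP(O)(OEt)2; LiN(i-Pr)2, 2.2 equiv) converts the methyl ketone into the terminal alkyne (5R)-7,7-dimethoxy-5-(prop-1-en-2-yl)hept-1-yne F7. Zirconium-catalysed carboalumination (AlMe3, Cp2ZrCl2, CH2Cl2; Negishi), then n-BuLi and paraformaldehyde, adds methyl and the hydroxymethyl carbon syn and should give 4 as the E isomer only. The Lewis-acidic aluminium reagent may attack the acetal, which is why this is not the first choice.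

## Further compounds

F1 | step 15 | 1β-bromoeudesm-11-en-4α-ol (5α-H, 7β-isopropenyl, 10β-methyl) | C=C(C)[C@@H]1CC[C@]2(C)[C@@H](C1)[C@](C)(O)CC[C@H]2Br
F2 | step 15 | 3-(2-hydroxy-3,4,6-trimethoxyphenyl)-3-(4α-hydroxyeudesm-11-en-1β-yl)-1-phenylpropan-1-one, both epimers at C3 of the propanone | C=C(C)[C@@H]1CC[C@]2(C)[C@@H](C1)[C@](C)(O)CC[C@H]2C(CC(=O)c1ccccc1)c1c(O)c(OC)c(OC)cc1OC
F3 | step 9 | (3R,6E)-8-hydroxy-6-methyl-3-(prop-1-en-2-yl)oct-6-enal | C=C(C)[C@H](CC/C(C)=C/CO)CC=O
F4 | step 9 | ethyl (2E,5R,8E)-10-hydroxy-2,8-dimethyl-5-(prop-1-en-2-yl)deca-2,8-dienoate | C=C(C)[C@H](CC/C(C)=C/CO)C/C=C(\C)C(=O)OCC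
F5 | step 9 | (2E,5R,8E)-2,8-dimethyl-5-(prop-1-en-2-yl)deca-2,8-diene-1,10-diol | C=C(C)[C@H](CC/C(C)=C/CO)C/C=C(\C)CO
F6 | step 9 | (2E,5R,8E)-1,10-dibromo-2,8-dimethyl-5-(prop-1-en-2-yl)deca-2,8-diene | C=C(C)[C@H](CC/C(C)=C/CBr)C/C=C(\C)CBr
F7 | step 2 | (5R)-7,7-dimethoxy-5-(prop-1-en-2-yl)hept-1-yne | C=C(C)[C@H](CCC#C)CC(OC)OC
A1 | alternative 1 | 2-methylidene-3-methyl-3-[4-methyl-5-(trimethylsilyl)pent-3-en-1-yl]-4-{[tri(propan-2-yl)silyl]oxymethyl}cyclohexan-1-one, C10 and C1 configured as in 24 | C[Si](C)(C)CC(C)=CCC[C@]1(C)C(=C)C(=O)CC[C@H]1CO[Si](C(C)C)(C(C)C)C(C)C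
A2 | alternative 1 | 4-oxo-15-nor-eudesm-11-ene with a 1β-CH2OSi(i-Pr)3 group | C=C(C)[C@@H]1CC[C@]2(C)[C@@H](C1)C(=O)CC[C@H]2CO[Si](C(C)C)(C(C)C)C(C)C
A3 | alternative 2 | 2-[1-(4α-triethylsilyloxyeudesm-11-en-1β-yl)prop-2-en-1-yl]-3,5,6-trimethoxyphenyl benzoate, benzylic carbon configured as C4′ of 24 | C=C(C)[C@@H]1CC[C@]2(C)[C@@H](C1)[C@](C)(O[Si](CC)(CC)CC)CC[C@H]2[C@@H](C=C)c1c(OC)cc(OC)c(OC)c1OC(=O)c1ccccc1
A4 | alternative 2 | C4 triethylsilyl ether of 24 | C=C(C)[C@@H]1CC[C@]2(C)[C@@H](C1)[C@](C)(O[Si](CC)(CC)CC)CC[C@H]2[C@H]1C=C(c2ccccc2)Oc2c(OC)c(OC)cc(OC)c21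
A5 | alternative 3 | 1-(1,1-dimethoxypent-4-en-2-yl)-1-methyl-2,4-di(prop-1-en-2-yl)cyclohexane, configured as C1, C10, C5 and C7 of 24 | C=C(C)[C@@H]1CC[C@@](C)([C@@H](CC=C)C(OC)OC)[C@@H](C1)C(C)=C
A6 | alternative 3 | eudesma-3,11-diene-1β-carbaldehyde dimethyl acetal | C=C(C)[C@@H]1CC[C@]2(C)[C@@H](C1)C(C)=CC[C@H]2C(OC)OC
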